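The tridepside is cut at its two aryl ester bonds into a ring A acid, a ring B hydroxyaldehyde and ring C as benzyl orsellinate. The plan rests on building ring C by vicinal difunctionalisation of an aryne, because ring C carries C6–CH3 and C1–CO2H on adjacent carbons, with oxygen at C2 next to the carboxyl carbon and a second oxygen at C4. In one flask the precursor, commercial 1-fluoro-3,5-dimethoxybenzene (fluorine meta to both methoxyls), becomes 3,5-dimethoxybenzyne, which accepts methyl from methyllithium and then carbon dioxide, forming both ring C carbon–carbon bonds in the orsellinic pattern. Mixed-anhydride depside couplings and one hydrogenolysis complete the synthesis.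

Key step: step 1

Remark: the target has no stereocentre, so no SMILES carries a stereodescriptor. In every ring the carbon bearing the carboxyl (or formyl) carbon is called C1.

Step 1
Reactants: 1 1-fluoro-3,5-dimethoxybenzene; 2 methyllithium; 3 carbon dioxide
Product: 7 2,4-dimethoxy-6-methylbenzoic acid, via 2-fluoro-4,6-dimethoxyphenyllithium 4 (not isolated), via 3,5-dimethoxybenzyne 5 (not isolated), via 2,4-dimethoxy-6-methylphenyllithium 6 (not isolated)
Conditions: MeLi (3 equiv), Et2O/THF, slow addition of 1 at −78 °C, then −78 → 0 °C; recool to −78 °C, dry CO2 (excess); aq. HCl work-up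
Reagents that add atoms: methyllithium [Li]C; carbon dioxide O=C=O
Why: Methyllithium first removes one of the two equivalent protons flanked by fluorine and a methoxyl to give 4, which expels LiF on warming to give aryne 5; a second methyllithium then adds to 5 and the resulting aryllithium 6 is carboxylated, so the C6–CH3 and C1–CO2H bonds of ring C arise in one flask. The closest known reaction type is carbolithiation of an alkoxy-substituted benzyne made from a haloarene, followed by an electrophilic quench, which is established for alkyllithiums, 3,5-dimethoxyhalobenzenes and carbon dioxide. No ring is closed and no stereocentre is created. Two selectivities are needed, the site of metalation and the direction of addition to the triple bond. The first is secured because fluorine is the stronger acidifying neighbour and only the anion beside fluorine can eliminate, so metalation between the two methoxyls is unproductive and can drain back by proton exchange; the second is secured because the inductively withdrawing methoxyl beside the triple bond stabilises the developing carbanion on the carbon next to it, which sends methyl to the former C–F carbon. Slow addition of 1 to excess methyllithium keeps the aryne concentration low so that 6 does not compete as a nucleophile, and the di-ortho-substituted carboxylate resists further attack by methyllithium at −78 °C.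

Step 2
Reactants: 7 2,4-dimethoxy-6-methylbenzoic acid
Product: 8 2,4-dihydroxy-6-methylbenzoic acid (orsellinic acid)
Conditions: BBr3 (4 equiv), CH2Cl2, −78 °C → rt; ice-water quench
Reagents that add atoms: none
Why: Lewis-acid aryl methyl ether cleavage, in which BBr3 complexes each ether oxygen and bromide removes the methyl by SN2, while working at or below room temperature with a cold quench avoids protodecarboxylation of the electron-rich acid.

Step 3
Reactants: 8 orsellinic acid
Product: 9 benzyl 2,4-dihydroxy-6-methylbenzoate (benzyl orsellinate)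
Conditions: BnBr (1.05 equiv), KHCO3, DMF, rt
Reagents that add atoms: benzyl bromide BrCc1ccccc1
Why: Chemoselective SN2 alkylation of a carboxylate, since hydrogen carbonate ionises the carboxylic acid but not the phenols, so benzyl bromide should give the ester alone.

Step 4
Reactants: 10 3,4,5-trimethoxytoluene
Product: 12 2,3,4-trimethoxy-6-methylbenzaldehyde, via aryl iminium chloride 11 (not isolated)
Conditions: POCl3, DMF, 0 → 70 °C; then ice-water
Reagents that add atoms: N,N-dimethylformamide CN(C)C=O; water O
Why: Vilsmeier–Haack formylation, in which the two open ring positions of 10 are equivalent and activated by an ortho and a para methoxyl, so a single aldehyde should form after hydrolysis of 11.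

Step 5
Reactants: 12 2,3,4-trimethoxy-6-methylbenzaldehyde
Product: 13 2,3,4-trimethoxy-6-methylbenzoic acid (ring A acid)
Conditions: NaClO2, NaH2PO4, 2-methyl-2-butene, t-BuOH/H2O, rt
Reagents that add atoms: sodium chlorite (NaClO2) [Na+].[O-]Cl=O
Why: Pinnick oxidation, in which chlorous acid adds to the aldehyde and fragments to the acid while 2-methyl-2-butene removes hypochlorous acid before it can chlorinate the electron-rich ring.

Step 6
Reactants: 13 2,3,4-trimethoxy-6-methylbenzoic acid; 14 2,4-dihydroxy-6-methylbenzaldehyde
Product: 16 4-formyl-3-hydroxy-5-methylphenyl 2,3,4-trimethoxy-6-methylbenzoate, via ring A mixed trifluoroacetic anhydride 15 (not isolated)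
Conditions: (CF3CO)2O, toluene, 0 °C → rt
Reagents that add atoms: none
Why: Depside esterification through a mixed trifluoroacetic anhydride, in which the hindered, electron-rich aroyl group is passed on in an acylium-like manner to the free 4-hydroxyl of 14, the 2-hydroxyl being held in a hydrogen bond to the formyl oxygen.

Step 7
Reactants: 16 4-formyl-3-hydroxy-5-methylphenyl 2,3,4-trimethoxy-6-methylbenzoate
Product: 17 3-(benzyloxy)-4-formyl-5-methylphenyl 2,3,4-trimethoxy-6-methylbenzoate
Conditions: BnBr, K2CO3, DMF, rt
Reagents that add atoms: benzyl bromide BrCc1ccccc1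
Why: Williamson ether synthesis on the acidic ortho-formyl phenol, during which the di-ortho-substituted aryl ester is too hindered to be attacked under anhydrous carbonate conditions.

Step 8
Reactants: 17 3-(benzyloxy)-4-formyl-5-methylphenyl 2,3,4-trimethoxy-6-methylbenzoate
Product: 18 2-(benzyloxy)-6-methyl-4-(2,3,4-trimethoxy-6-methylbenzoyloxy)benzoic acid (ring A–ring B acid)
Conditions: NaClO2, NaH2PO4, 2-methyl-2-butene, t-BuOH/H2O, rt
Reagents that add atoms: sodium chlorite (NaClO2) [Na+].[O-]Cl=O
Why: Pinnick oxidation at about pH 4, which turns the formyl group into the ring B carboxyl and leaves the aryl ester, the benzyl ether and the methyl ethers untouched.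

Step 9
Reactants: 18 ring A–ring B acid; 9 benzyl orsellinate
Product: 20 benzyl 4-{[2-(benzyloxy)-6-methyl-4-(2,3,4-trimethoxy-6-methylbenzoyloxy)benzoyl]oxy}-2-hydroxy-6-methylbenzoate, via ring A–ring B mixed trifluoroacetic anhydride 19 (not isolated)
Conditions: (CF3CO)2O, toluene, 0 °C → rt
Reagents that add atoms: none
Why: Depside esterification through a mixed trifluoroacetic anhydride, selective for the 4-hydroxyl of 9 because the 2-hydroxyl is chelated to the ester carbonyl and shielded by it, with the ring B 2-oxygen blocked as its benzyl ether so that 18 cannot acylate itself.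

Step 10
Reactants: 20 doubly benzylated tridepside
Product: 21 2-hydroxy-4-{[2-hydroxy-6-methyl-4-(2,3,4-trimethoxy-6-methylbenzoyloxy)benzoyl]oxy}-6-methylbenzoic acid (target, CNP0332884.0)
Conditions: H2 (1 atm), 10% Pd/C, EtOAc, rt
Reagents that add atoms: none
Why: Catalytic hydrogenolysis cleaves the benzylic C–O bonds of the ring B ether and the ring C ester together under neutral conditions that leave both depside ester bonds and the decarboxylation-prone acid intact.

Compound list
1 | 1-fluoro-3,5-dimethoxybenzene | COc1cc(F)cc(OC)c1 | starting material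
2 | methyllithium | [Li]C | starting material
3 | carbon dioxide | O=C=O | starting material
4 | 2-fluoro-4,6-dimethoxyphenyllithium | [Li]c1c(F)cc(OC)cc1OC | intermediate
5 | 3,5-dimethoxybenzyne (1,2-didehydro-3,5-dimethoxybenzene) | COC1=CC(OC)=CC#C1 | intermediate
6 | 2,4-dimethoxy-6-methylphenyllithium | [Li]c1c(C)cc(OC)cc1OC | intermediate
7 | 2,4-dimethoxy-6-methylbenzoic acid | COc1cc(C)c(C(=O)O)c(OC)c1 | intermediate
8 | 2,4-dihydroxy-6-methylbenzoic acid (orsellinic acid) | Cc1cc(O)cc(O)c1C(=O)O | intermediate
9 | benzyl 2,4-dihydroxy-6-methylbenzoate (benzyl orsellinate) | Cc1cc(O)cc(O)c1C(=O)OCc1ccccc1 | intermediate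
10 | 3,4,5-trimethoxytoluene | COc1cc(C)cc(OC)c1OC | starting material
11 | N,N-dimethyl-(2,3,4-trimethoxy-6-methylbenzylidene)iminium chloride | C[N+](C)=Cc1c(C)cc(OC)c(OC)c1OC.[Cl-] | intermediate
12 | 2,3,4-trimethoxy-6-methylbenzaldehyde | COc1cc(C)c(C=O)c(OC)c1OC | intermediate
13 | 2,3,4-trimethoxy-6-methylbenzoic acid | COc1cc(C)c(C(=O)O)c(OC)c1OC | intermediate
14 | 2,4-dihydroxy-6-methylbenzaldehyde | Cc1cc(O)cc(O)c1C=O | starting material
15 | 2,3,4-trimethoxy-6-methylbenzoic trifluoroacetic anhydride | COc1cc(C)c(C(=O)OC(=O)C(F)(F)F)c(OC)c1OC | intermediate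
16 | 4-formyl-3-hydroxy-5-methylphenyl 2,3,4-trimethoxy-6-methylbenzoate | COc1cc(C)c(C(=O)Oc2cc(C)c(C=O)c(O)c2)c(OC)c1OC | intermediate
17 | 3-(benzyloxy)-4-formyl-5-methylphenyl 2,3,4-trimethoxy-6-methylbenzoate | COc1cc(C)c(C(=O)Oc2cc(C)c(C=O)c(OCc3ccccc3)c2)c(OC)c1OC | intermediate
18 | 2-(benzyloxy)-6-methyl-4-(2,3,4-trimethoxy-6-methylbenzoyloxy)benzoic acid | COc1cc(C)c(C(=O)Oc2cc(C)c(C(=O)O)c(OCc3ccccc3)c2)c(OC)c1OC | intermediate
19 | 2-(benzyloxy)-6-methyl-4-(2,3,4-trimethoxy-6-methylbenzoyloxy)benzoic trifluoroacetic anhydride | COc1cc(C)c(C(=O)Oc2cc(C)c(C(=O)OC(=O)C(F)(F)F)c(OCc3ccccc3)c2)c(OC)c1OC | intermediate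
20 | benzyl 4-{[2-(benzyloxy)-6-methyl-4-(2,3,4-trimethoxy-6-methylbenzoyloxy)benzoyl]oxy}-2-hydroxy-6-methylbenzoate | COc1cc(C)c(C(=O)Oc2cc(C)c(C(=O)Oc3cc(C)c(C(=O)OCc4ccccc4)c(O)c3)c(OCc3ccccc3)c2)c(OC)c1OC | intermediate
21 | 2-hydroxy-4-{[2-hydroxy-6-methyl-4-(2,3,4-trimethoxy-6-methylbenzoyloxy)benzoyl]oxy}-6-methylbenzoic acid | COc1cc(C)c(C(=O)Oc2cc(C)c(C(=O)Oc3cc(C)c(C(=O)O)c(O)c3)c(O)c2)c(OC)c1OC | target

Total step count: 10
Longest linear sequence: 7 steps (steps 4, 5, 6, 7, 8, 9, 10). The ring C branch runs through steps 1, 2, 3 and joins at step 9.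

Steps most likely to fail

1. Step 1. The step may suffer from metalation between the two methoxyls instead of beside fluorine. The product aryllithium may also capture the aryne in place of methyllithium, or the aryllithium may be protonated by unreacted substrate before carboxylation. The fallback takes the ring C skeleton from an existing orcinol aldehyde instead of assembling it on an aryne. It sets out from 14, which is O-methylated twice (MeI, K2CO3, DMF) to 2,4-dimethoxy-6-methylbenzaldehyde F1. Pinnick oxidation of this aldehyde (NaClO2, NaH2PO4, 2-methyl-2-butene) gives 7, where the route is rejoined.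

2. Step 2. The electron-rich free acid may undergo protodecarboxylation under Lewis or Brønsted acid, or the unchelated C4 methyl ether may be cleaved incompletely. The fallback masks the carboxyl before the ethers are cleaved. It sets out from 7, which is esterified (MeI, K2CO3, DMF) to methyl 2,4-dimethoxy-6-methylbenzoate F2. BBr3 in CH2Cl2 then removes both aryl methyl groups on a substrate that cannot lose CO2, giving methyl 2,4-dihydroxy-6-methylbenzoate F3. Brief treatment with cold concentrated H2SO4 (acylium-type hydrolysis of a di-ortho-substituted benzoate), followed by pouring on ice, gives 8, where the route is rejoined.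

3. Step 9. Acyl transfer may be slow, because the ring B carboxyl is flanked by benzyloxy and methyl and deactivated by the 4-acyloxy group. Trifluoroacetylation of the phenol or acylation at the chelated hydroxyl could then compete. The fallback couples ring B unprotected under carbodiimide activation. It sets out from 18, which is hydrogenolysed (H2, Pd/C, EtOAc) to 2-hydroxy-6-methyl-4-(2,3,4-trimethoxy-6-methylbenzoyloxy)benzoic acid F4. Dicyclohexylcarbodiimide in toluene joins this less crowded, internally hydrogen-bonded acid to the 4-hydroxyl of 9. The product is benzyl 2-hydroxy-4-{[2-hydroxy-6-methyl-4-(2,3,4-trimethoxy-6-methylbenzoyloxy)benzoyl]oxy}-6-methylbenzoate F5. Hydrogenolysis (H2, Pd/C, EtOAc) then gives 21, where the route is rejoined.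

Further compounds
F1 | step 1 | 2,4-dimethoxy-6-methylbenzaldehyde | COc1cc(C)c(C=O)c(OC)c1
F2 | step 2 | methyl 2,4-dimethoxy-6-methylbenzoate | COC(=O)c1c(C)cc(OC)cc1OC
F3 | step 2 | methyl 2,4-dihydroxy-6-methylbenzoate | COC(=O)c1c(C)cc(O)cc1O
F4 | step 9 | 2-hydroxy-6-methyl-4-(2,3,4-trimethoxy-6-methylbenzoyloxy)benzoic acid | COc1cc(C)c(C(=O)Oc2cc(C)c(C(=O)O)c(O)c2)c(OC)c1OC
F5 | step 9 | benzyl 2-hydroxy-4-{[2-hydroxy-6-methyl-4-(2,3,4-trimethoxy-6-methylbenzoyloxy)benzoyl]oxy}-6-methylbenzoate | COc1cc(C)c(C(=O)Oc2cc(C)c(C(=O)Oc3cc(C)c(C(=O)OCc4ccccc4)c(O)c3)c(O)c2)c(OC)c1OC
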